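The data are calculated for substances that don't exist; the scatter is artificial.

A percentage point of free monomer, once lost, stands either as monomer in chains or as uncatalysed product, so I count in points of the charge.

| flask | free monomer | transfer agent | initiator | temperature | remark | time |
|---|---|---|---|---|---|---|
| cedar | 0.76 M | 3.8 mM | 38 mM | 12 °C | run made earlier |  |
| birch | 0.76 M | 5.7 mM | 38 mM | 40 °C | run made earlier |  |
| oak | 0.76 M | 7.6 mM | 57 mM | 12 °C | run made earlier |  |
| dawn | 0.76 M | 7.60 mM | 38 mM | 25 °C |  | 2.0 d |
| spring | 0.76 M | 7.60 mM | 38 mM |  | at 0 °C until 30 h, from then on at 50 °C | 2.0 d |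
| winter | 0.76 M | 7.60 mM | 38 mM | 50 °C |  | 2.0 d |
| summer | 0.76 M | 7.60 mM | 38 mM | 0 °C |  | 2.0 d |

cedar run (percent of the free monomer charged)

| time / d | monomer in chains / % | free monomer / % |
|---|---|---|
| 0.333 | 7 | 95 |
| 0.625 | 5 | 94 |
| 1.67 | 14 | 70 |
| 4.00 | 38 | 45 |

birch run (percent of the free monomer charged)

| time / h | monomer in chains / % | free monomer / % |
|---|---|---|
| 2.00 | 8 | 70 |
| 4.00 | 10 | 46 |
| 10.0 | 13 | 12 |
| 25.0 | 18 | 2 |

oak run (percent of the free monomer charged)

| time / d | monomer in chains / % | free monomer / % |
|---|---|---|
| 0.500 | 8 | 94 |
| 1.25 | 18 | 75 |
| 2.50 | 35 | 49 |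
| 4.00 | 44 | 34 |

(standard deviation of a reading: 2 percentage points)

- steps thought possible: free monomer + initiator -> living end + monomer in chains; free monomer + living end -> monomer in chains + living end; living end + transfer agent -> dead chain; free monomer -> uncatalysed product; living end -> dead end

- the flask that comes out highest in amount of monomer in chains, in percent of the free monomer charged, or "all alike" when all lie within 1.5 percentage points (dawn / spring / winter / summer / all alike)
- monomer in chains at the end, in percent of the free monomer charged, dawn
- monomer in chains at the end, in percent of the free monomer charged, spring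
- monomer in chains at the end, in percent of the free monomer charged, winter
- monomer in chains at the end, in percent of the free monomer charged, summer

In the readings, uncatalysed product is what is missing from the sum. I call monomer in chains divided by uncatalysed product the chain odds, a selectivity factor. Cedar at its last reading gives chain odds of 2.24, and birch at its last reading gives 0.225. Both are readings and carry the scatter.

I draw the logarithm of the odds as a straight line in temperature. Cedar and birch differ in transfer agent too, so this line is a rough reckoning. I do the same for the loss of free monomer, read as first order: it reads 0.200 d⁻¹ in cedar and 4.66 d⁻¹ in birch.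

For dawn this gives odds of 0.770, so 43.5 % of the lost monomer goes into chains. The loss rate is 0.862 d⁻¹, so conversion is 82.2 %. My dawn figure is 35.7 %.

Now I turn the question round. I take winter as fully converted, so its answer is its share. Its odds of 0.0991 give 9.02 %. For winter to beat dawn, dawn's conversion has to lie under 20.7 %, and I reckon it far above that. Summer's answer is a part of its conversion, which I reckon at 9.83 %, less than my dawn figure. Spring ends at winter's temperature, so I expect it near winter. I commit to dawn.

The forecast also names dawn, with 24 % for dawn, lower than my figure, 13 % for spring, 11 % for winter, where “the side reaction dominates”, and 9 % for summer.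

The flasks give 29.9 % for dawn, 13.7 % for spring, 11.8 % for winter and 4.57 % for summer, so dawn is highest.

    free monomer + initiator → living end + monomer in chains (k = 0.148 L mol⁻¹ h⁻¹, Ea = 74.0 kJ mol⁻¹)
    free monomer + living end → monomer in chains + living end, rate k2*[living end]*[free monomer] (k = 0.886 L mol⁻¹ h⁻¹, Ea = 54.0 kJ mol⁻¹)
    living end + transfer agent → dead chain (kL = 0.828 L mol⁻¹ h⁻¹, Ea = 77.0 kJ mol⁻¹)
    free monomer → uncatalysed product (k = 0.0218 h⁻¹, Ea = 100 kJ mol⁻¹)
    living end → dead end (k = 0.0479 h⁻¹, Ea = 88.0 kJ mol⁻¹)
    (constants at 25 °C)

Dawn ends with chain odds of 0.595, less than the 0.770 I drew. Winter ends with odds of 0.133, more than the 0.0991 the same line gives. Winter's free monomer stands at 0 %, so its answer is its share. The step from free monomer to uncatalysed product costs winter 13 percentage points of monomer in chains: without that step, winter ends at 24.4 %.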